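Slowness is the price of a long interval, for the last portion of substrate goes in later with every added hour, so before the next flask we settle whether 3.0 h between portions may stay, or must be lengthened so that substrate and tautomer have come close to balance before the next portion arrives.

| flask | substrate | gas | remark | time |
|---|---|---|---|---|
| grey | 0.075 M (in portions, 4) | 4 mM (held) | run made earlier; portions every 3.0 h |  |
| flask | 0.050 M (in portions, 4) | 4.0 mM (held) | the portions of substrate follow each other after 3.0 h, the first at the start | 12 h |

grey run (percent of the substrate charged)

| time / min | tautomer / % | target / % | substrate / % | isomer of the product / % |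
|---|---|---|---|---|
| 10.0 | 1.6 | 0 | 23.4 | 0.7 |
| 20.0 | 3.6 | 0.4 | 21.7 | 0 |
| 30.0 | 4.4 | 0 | 20.5 | 0 |
| 40.0 | 5.7 | 0 | 19.1 | 0 |
| 50.0 | 6.8 | 0.4 | 18.8 | 0 |
| 60.0 | 6.6 | 0.1 | 17.0 | 0.4 |
| 80.0 | 8.5 | 0.6 | 16.1 | 0.1 |

(standard deviation of a reading: 0.3 percentage points)

- what is said of target includes crystals
- crystals is a solid; its amount is given per volume of the solution
- at the start none of reagent is dissolved
- the earlier runs were read with a standard deviation of 0.3 percentage points
- reactions considered so far: gas <-> reagent; reagent + tautomer -> target; substrate + reagent -> isomer of the product; substrate <-> tautomer; crystals <-> target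
- percentages count the whole charge, also what has not yet gone in

1. the species in which most of what was charged as substrate, at 12 h sits (substrate / isomer of the product / tautomer / target)
2. the largest share itself, whichever of these holds it, in percent of the substrate charged

1. We take as the zero of our scale the symmetric case, substrate and tautomer holding equal fractions of the charge, and call substrate minus tautomer the imbalance. In the grey run it reads 22 percentage points at 10.0 min and 7.6 points at 80.0 min.

2. From these two readings we get 0.903 h⁻¹, the relaxation rate of the pair, the rate at which the imbalance of this pre-equilibrium shrinks. We take it as first-order, so it carries from the grey run to the flask.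

3. The time 1.11 h is shorter than the interval, and one interval leaves a fraction 0.0666 of a portion's imbalance, so we keep the interval and the charge as they are.

4. In the flask, the last portion, 25.0% of the charge, enters at 9.00 h and keeps an imbalance of 1.66% at 12 h. Target and isomer of the product together read 0.7 points at the last grey reading, at 80.0 min, before the second portion at 3.0 h, and with a scatter of 0.3 points per reading that cannot size their share at 12 h, so we leave that drain unreckoned and commit to substrate, at 50.8% before the drain is taken off.

The forecast, lower than our figure, gives substrate at 39%, from 32% to 46%, and adds “The choice between substrate and tautomer is close”.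

The flask gives substrate at 48.5%, with tautomer at 44.4%.

    gas ⇌ reagent, rate k1*(csat - [reagent]) (kL = 1.90 h⁻¹)
    reagent + tautomer → target (k = 2.80 M⁻¹ h⁻¹)
    substrate + reagent → isomer of the product (k = 2.50 M⁻¹ h⁻¹)
    substrate ⇌ tautomer (K = 0.950, k = 0.440 h⁻¹)
    crystals ⇌ target, rate k5*(cs5 - [target]) while solid is left; crystals form when [target] > cs5 (solubility = 12.0 mM, k = 0.540 h⁻¹)

At 12 h the flask's imbalance is 4.1 points, against our 1.66%. The neighbouring flask, the same charge read at 20 h, has had 11.0 h since its last portion, and for that time our rate leaves 0.00121% of the charge as imbalance. That neighbour holds substrate 44.0% and tautomer 41.8%, an imbalance of 2.2 points.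

The runs stem from a simulated flask from invented constants; scatter was added.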